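**Retrosynthetic overview**
1. Feature (Ar = 3,4,5-trimethoxyphenyl; oxolane O1, C2 (Ar), C3 (bearing C6H2OH), C4 (bearing the aroyl carbon C7), C5H2): C6 on C3 is cis to the C2 aryl group and lies four bonds from the oxygen on C7, so an O–SiMe2–CH2 tether on that oxygen can carry C6 to C3 through a six-membered 1,2-oxasilinane.
2. Target 26 ⇐ inversion of C4 at the ketone stage ⇐ diol 22 ⇐ Tamao oxidation of the C6–Si bond of the cis-fused oxasilinane–oxolane 21.
3. 21 ⇐ C3–C6 bond by 6-exo radical closure of the (bromomethyl)dimethylsilyl ether 20 onto the C2=C3 enol ether of a 2-aryl-4,5-dihydrofuran.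
4. Dihydrofuran 18 ⇐ cyclodehydration (O1–C2) of γ-hydroxy ketone 16 ⇐ Evans syn aldol (C4–C7) of imide 8 with aldehyde 9; 8 ⇐ aryl Grignard reagent, succinic anhydride, Wittig methylenation and auxiliary 6.
5. Ring order: the oxolane first (as the dihydrofuran, step 8), then the temporary oxasilinane (step 11), which is opened again in step 12.

Key step: step 11

Assumption: C7 ends as a ketone, so its carbinol configuration is free and the reliable Evans syn adduct is used; the locants C2–C7 of the overview are kept for every compound.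

Step 1
Reactants: 1 5-bromo-1,2,3-trimethoxybenzene; 2 succinic anhydride
Product: 4 4-oxo-4-(3,4,5-trimethoxyphenyl)butanoic acid, via (3,4,5-trimethoxyphenyl)magnesium bromide 3 (not isolated)
Conditions: Mg, I2 (cat.), THF, 40 °C; then added to 2 (1.5 equiv), THF, −78 °C → rt; 1 M HCl
Reagents that add atoms: none
Why: Grignard formation and mono-acylation by a cyclic anhydride, where inverse addition at low temperature to excess anhydride leaves a carboxylate-bearing ketone that is far less electrophilic than the anhydride, so the γ-keto acid should be the main product.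

Step 2
Reactants: 4 4-oxo-4-(3,4,5-trimethoxyphenyl)butanoic acid
Product: 5 4-(3,4,5-trimethoxyphenyl)pent-4-enoic acid
Conditions: Ph3PCH3Br (2.5 equiv), KOtBu (3.5 equiv), THF, 0 °C → rt; 1 M HCl
Reagents that add atoms: methyltriphenylphosphonium bromide, C[P+](c1ccccc1)(c1ccccc1)c1ccccc1.[Br-]
Why: Wittig methylenation with excess ylide, which first deprotonates the acid and then converts the aryl ketone into the 1,1-disubstituted alkene, a masked C2 ketone that cannot enolise in the aldol step.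

Step 3
Reactants: 5 4-(3,4,5-trimethoxyphenyl)pent-4-enoic acid; 6 (R)-4-benzyl-2-oxazolidinone
Product: 8 (R)-4-benzyl-3-[4-(3,4,5-trimethoxyphenyl)pent-4-enoyl]-2-oxazolidinone, via mixed pivalic anhydride 7 (not isolated)
Conditions: PivCl, Et3N, THF, −20 °C; then 6, LiCl, −20 °C → rt
Reagents that add atoms: none
Why: N-acylation of the oxazolidinone through the mixed pivalic anhydride under LiCl/Et3N activation, the hindered pivaloyl carbonyl directing attack to the pentenoyl carbonyl and the auxiliary stereocentre staying untouched.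

Step 4
Reactants: 8 (R)-4-benzyl-3-[4-(3,4,5-trimethoxyphenyl)pent-4-enoyl]-2-oxazolidinone; 9 3,4,5-trimethoxybenzaldehyde
Product: 12 (R)-4-benzyl-3-[(2R)-2-[(R)-hydroxy(3,4,5-trimethoxyphenyl)methyl]-4-(3,4,5-trimethoxyphenyl)pent-4-enoyl]-2-oxazolidinone, via Z-dibutylboron enolate 10 (not isolated), via dibutylboron aldolate 11 (not isolated)
Conditions: Bu2BOTf, iPr2NEt, CH2Cl2, −78 → 0 °C; 9, −78 → 0 °C; pH 7 buffer, MeOH, 30% H2O2, 0 °C
Reagents that add atoms: none
Why: Evans syn aldol reaction, in which the Z boron enolate adds to the aldehyde through a chair Zimmerman–Traxler transition state with the benzyl group of the auxiliary shielding one enolate face, forming the C4–C7 bond and setting C4 and C7 syn (both R in the adduct).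

Step 5
Reactants: 12 (R)-4-benzyl-3-[(2R)-2-[(R)-hydroxy(3,4,5-trimethoxyphenyl)methyl]-4-(3,4,5-trimethoxyphenyl)pent-4-enoyl]-2-oxazolidinone
Product: 13 (R)-4-benzyl-3-[(2R)-2-[(R)-(tert-butyldimethylsilyloxy)(3,4,5-trimethoxyphenyl)methyl]-4-(3,4,5-trimethoxyphenyl)pent-4-enoyl]-2-oxazolidinone
Conditions: TBSOTf, 2,6-lutidine, CH2Cl2, 0 °C
Reagents that add atoms: tert-butyldimethylsilyl triflate, CC(C)(C)[Si](C)(C)OS(=O)(=O)C(F)(F)F
Why: Silyl ether formation with a silyl triflate and a hindered base, which avoids retro-aldol cleavage and masks the C7 hydroxyl so that only the future O1 can later close onto C2.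

Step 6
Reactants: 13 (R)-4-benzyl-3-[(2R)-2-[(R)-(tert-butyldimethylsilyloxy)(3,4,5-trimethoxyphenyl)methyl]-4-(3,4,5-trimethoxyphenyl)pent-4-enoyl]-2-oxazolidinone
Product: 14 (2S)-2-[(R)-(tert-butyldimethylsilyloxy)(3,4,5-trimethoxyphenyl)methyl]-4-(3,4,5-trimethoxyphenyl)pent-4-en-1-ol
Conditions: LiBH4, MeOH (1 equiv), THF, 0 °C → rt
Reagents that add atoms: none
Why: Reductive cleavage of the N-acyl oxazolidinone by LiBH4 at the exocyclic carbonyl, which frees the auxiliary and gives the primary alcohol (future C5–O1) without enolisation, so C4 keeps its configuration (the descriptor changes to S only through the priority rules).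

Step 7
Reactants: 14 (2S)-2-[(R)-(tert-butyldimethylsilyloxy)(3,4,5-trimethoxyphenyl)methyl]-4-(3,4,5-trimethoxyphenyl)pent-4-en-1-ol
Product: 16 (3S)-3-[(R)-(tert-butyldimethylsilyloxy)(3,4,5-trimethoxyphenyl)methyl]-4-hydroxy-1-(3,4,5-trimethoxyphenyl)butan-1-one, via vicinal diol 15 (not isolated)
Conditions: OsO4 (2 mol %), NaIO4 (4 equiv), 2,6-lutidine, dioxane/H2O 3:1, rt
Reagents that add atoms: osmium tetroxide, O=[Os](=O)(=O)=O; sodium periodate, [Na+].[O-][I](=O)(=O)=O
Why: Lemieux–Johnson oxidative cleavage, in which OsO4 dihydroxylates the 1,1-disubstituted alkene and periodate cleaves the diol to the C2 aryl ketone and formaldehyde, chosen over ozone because it should spare the two electron-rich arenes.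

Step 8
Reactants: 16 (3S)-3-[(R)-(tert-butyldimethylsilyloxy)(3,4,5-trimethoxyphenyl)methyl]-4-hydroxy-1-(3,4,5-trimethoxyphenyl)butan-1-one
Product: 18 tert-butyldimethylsilyl ether of (R)-[(3S)-5-(3,4,5-trimethoxyphenyl)-2,3-dihydrofuran-3-yl](3,4,5-trimethoxyphenyl)methanol, via cyclic hemiketal 17 (not isolated)
Conditions: PPTS (cat.), 4 Å MS, toluene, 80 °C; then Et3N
Reagents that add atoms: none
Why: Acid-catalysed cyclodehydration, in which the primary hydroxyl closes onto the ketone to give the five-membered hemiketal, and this loses water through the aryl-stabilised oxocarbenium ion and a C3 proton to give the conjugated 2-aryl enol ether, water removal by sieves driving the equilibrium and C4 not being involved.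

Step 9
Reactants: 18 tert-butyldimethylsilyl ether of (R)-[(3S)-5-(3,4,5-trimethoxyphenyl)-2,3-dihydrofuran-3-yl](3,4,5-trimethoxyphenyl)methanol
Product: 19 (R)-[(3S)-5-(3,4,5-trimethoxyphenyl)-2,3-dihydrofuran-3-yl](3,4,5-trimethoxyphenyl)methanol
Conditions: Bu4NF, THF, 0 °C → rt; H2O work-up
Reagents that add atoms: none
Why: Fluoride-mediated desilylation in a basic medium, in which the acid-labile enol ether should neither hydrolyse nor add the freed C7 hydroxyl to C2.

Step 10
Reactants: 19 (R)-[(3S)-5-(3,4,5-trimethoxyphenyl)-2,3-dihydrofuran-3-yl](3,4,5-trimethoxyphenyl)methanol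
Product: 20 (bromomethyl)dimethylsilyl ether of (R)-[(3S)-5-(3,4,5-trimethoxyphenyl)-2,3-dihydrofuran-3-yl](3,4,5-trimethoxyphenyl)methanol
Conditions: BrCH2SiMe2Cl, Et3N, DMAP (cat.), CH2Cl2, 0 °C; filtered and used without chromatography
Reagents that add atoms: (bromomethyl)chlorodimethylsilane, C[Si](C)(Cl)CBr
Why: Silylation of the secondary alcohol by the reactive chlorosilane under amine base, which installs the radical precursor on the C7 oxygen while the medium stays basic for the enol ether.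

Step 11
Reactants: 20 (bromomethyl)dimethylsilyl ether of (R)-[(3S)-5-(3,4,5-trimethoxyphenyl)-2,3-dihydrofuran-3-yl](3,4,5-trimethoxyphenyl)methanol
Product: 21 cis-fused oxasilinane–oxolane (2S,3R,4S,7R), in which the ring C3–C6H2–SiMe2–O–C7H(Ar)–C4 is fused across C3–C4 to the oxolane O1–C2H(Ar)–C3–C4–C5H2 and the C2 aryl group, C6 and C7 lie on one face of the oxolane
Conditions: Bu3SnH (1.3 equiv) and AIBN (0.2 equiv) added over 6 h, benzene (0.01 M), 80 °C
Reagents that add atoms: none
Why: Bu3Sn• abstracts bromine from 20 to give the silylmethyl radical at C6, which adds to C3 of the enol ether and closes the temporary 1,2-oxasilinane (ring C6–Si–O–C7–C4–C3) in the 6-exo-trig mode, the closest known reaction type being the silicon-tethered radical cyclisation of (bromomethyl)dimethylsilyl ethers of allylic and homoallylic alcohols that precedes a Tamao oxidation. The radical is tied to the ring through O–C7–C4, so it can reach only the lobe of C3 on the face that carries the C4–C7 bond, which sets C3 with C6 cis to C7 and makes the ring fusion cis. The adduct radical at C2 is stabilised by the aryl group and by O1, and Bu3SnH should deliver hydrogen to it from the convex face, anti to the C3–C6 bond and the fused ring, which sets C2 with the aryl group cis to C6. The step needs 6-exo rather than 7-endo closure, which is secured because C3 is the unsubstituted CH terminus and attack there gives the doubly stabilised radical, whereas C2 is fully substituted. It also needs cyclisation to outrun direct reduction of the silylmethyl radical and 1,5-hydrogen transfer from the allylic C4–H, which slow addition of the stannane at high dilution and the styrene-type acceptor should favour.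

Step 12
Reactants: 21 cis-fused oxasilinane–oxolane (2S,3R,4S,7R)
Product: 22 (R)-[(3S,4S,5S)-4-(hydroxymethyl)-5-(3,4,5-trimethoxyphenyl)oxolan-3-yl](3,4,5-trimethoxyphenyl)methanol
Conditions: 30% H2O2, KF, KHCO3, THF/MeOH 1:1, rt → 40 °C
Reagents that add atoms: hydrogen peroxide, OO
Why: Tamao oxidation, in which fluoride and peroxide add to silicon, C6 migrates from silicon to oxygen and the Si–O bonds are hydrolysed, turning the tether carbon into the C6 hydroxymethyl group and freeing the C7 hydroxyl without touching C2, C3 or C4.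

Step 13
Reactants: 22 (R)-[(3S,4S,5S)-4-(hydroxymethyl)-5-(3,4,5-trimethoxyphenyl)oxolan-3-yl](3,4,5-trimethoxyphenyl)methanol
Product: 23 (R)-[(3S,4S,5S)-4-[(tert-butyldimethylsilyloxy)methyl]-5-(3,4,5-trimethoxyphenyl)oxolan-3-yl](3,4,5-trimethoxyphenyl)methanol
Conditions: TBSCl (1.05 equiv), imidazole, CH2Cl2, 0 °C
Reagents that add atoms: tert-butyldimethylsilyl chloride, CC(C)(C)[Si](C)(C)Cl
Why: Selective silylation of the primary C6 hydroxyl over the hindered secondary benzylic C7 hydroxyl on steric grounds, which also prevents the later cis keto alcohol from closing to a bicyclic hemiketal.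

Step 14
Reactants: 23 (R)-[(3S,4S,5S)-4-[(tert-butyldimethylsilyloxy)methyl]-5-(3,4,5-trimethoxyphenyl)oxolan-3-yl](3,4,5-trimethoxyphenyl)methanol
Product: 24 [(3S,4S,5S)-4-[(tert-butyldimethylsilyloxy)methyl]-5-(3,4,5-trimethoxyphenyl)oxolan-3-yl](3,4,5-trimethoxyphenyl)methanone (all-cis)
Conditions: Dess–Martin periodinane, CH2Cl2, 0 °C → rt
Reagents that add atoms: none
Why: Dess–Martin oxidation of the secondary benzylic alcohol to the aryl ketone under mild conditions that leave the silyl ether, the benzylic ring ether and the arenes intact.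

Step 15
Reactants: 24 [(3S,4S,5S)-4-[(tert-butyldimethylsilyloxy)methyl]-5-(3,4,5-trimethoxyphenyl)oxolan-3-yl](3,4,5-trimethoxyphenyl)methanone
Product: 25 [(3R,4S,5S)-4-[(tert-butyldimethylsilyloxy)methyl]-5-(3,4,5-trimethoxyphenyl)oxolan-3-yl](3,4,5-trimethoxyphenyl)methanone
Conditions: DBU (0.3 equiv), CH2Cl2, rt
Reagents that add atoms: none
Why: Thermodynamic epimerisation through the ketone enolate, in which C4–H is the only acidic C–H and reprotonation should place the aroyl group trans to the C3 substituent to relieve the all-cis strain (C4 becomes R as in the target), while loss of O1 by β-elimination would be the reverse of a disfavoured 5-endo-trig closure.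

Step 16
Reactants: 25 [(3R,4S,5S)-4-[(tert-butyldimethylsilyloxy)methyl]-5-(3,4,5-trimethoxyphenyl)oxolan-3-yl](3,4,5-trimethoxyphenyl)methanone
Product: 26 [(3R,4S,5S)-4-(hydroxymethyl)-5-(3,4,5-trimethoxyphenyl)oxolan-3-yl](3,4,5-trimethoxyphenyl)methanone (target)
Conditions: Bu4NF, AcOH, THF, 0 °C → rt
Reagents that add atoms: none
Why: Fluoride desilylation buffered with acetic acid, which should free the primary alcohol without base-induced change at C4 or acid-induced opening of the benzylic ether at C2.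

**Compound list**
1 | 5-bromo-1,2,3-trimethoxybenzene | COc1cc(Br)cc(OC)c1OC | starting material
2 | succinic anhydride | O=C1CCC(=O)O1 | starting material
3 | (3,4,5-trimethoxyphenyl)magnesium bromide (formed in the flask) | COc1cc([Mg]Br)cc(OC)c1OC | intermediate
4 | 4-oxo-4-(3,4,5-trimethoxyphenyl)butanoic acid | OC(=O)CCC(=O)c1cc(OC)c(OC)c(OC)c1 | intermediate
5 | 4-(3,4,5-trimethoxyphenyl)pent-4-enoic acid | OC(=O)CCC(=C)c1cc(OC)c(OC)c(OC)c1 | intermediate
6 | (R)-4-benzyl-2-oxazolidinone | O=C1N[C@H](Cc2ccccc2)CO1 | starting material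
7 | mixed pivalic anhydride of 5 (formed in the flask) | CC(C)(C)C(=O)OC(=O)CCC(=C)c1cc(OC)c(OC)c(OC)c1 | intermediate
8 | (R)-4-benzyl-3-[4-(3,4,5-trimethoxyphenyl)pent-4-enoyl]-2-oxazolidinone | C=C(CCC(=O)N1C(=O)OC[C@H]1Cc1ccccc1)c1cc(OC)c(OC)c(OC)c1 | intermediate
9 | 3,4,5-trimethoxybenzaldehyde | COc1cc(C=O)cc(OC)c1OC | starting material
10 | Z-dibutylboron enolate of 8 (formed in the flask) | CCCCB(CCCC)O/C(=C\CC(=C)c1cc(OC)c(OC)c(OC)c1)N1C(=O)OC[C@H]1Cc1ccccc1 | intermediate
11 | dibutylboron aldolate of 12 (formed in the flask) | CCCCB(CCCC)O[C@@H](c1cc(OC)c(OC)c(OC)c1)[C@@H](CC(=C)c1cc(OC)c(OC)c(OC)c1)C(=O)N1C(=O)OC[C@H]1Cc1ccccc1 | intermediate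
12 | (R)-4-benzyl-3-[(2R)-2-[(R)-hydroxy(3,4,5-trimethoxyphenyl)methyl]-4-(3,4,5-trimethoxyphenyl)pent-4-enoyl]-2-oxazolidinone | O[C@@H](c1cc(OC)c(OC)c(OC)c1)[C@@H](CC(=C)c1cc(OC)c(OC)c(OC)c1)C(=O)N1C(=O)OC[C@H]1Cc1ccccc1 | intermediate
13 | (R)-4-benzyl-3-[(2R)-2-[(R)-(tert-butyldimethylsilyloxy)(3,4,5-trimethoxyphenyl)methyl]-4-(3,4,5-trimethoxyphenyl)pent-4-enoyl]-2-oxazolidinone | CC(C)(C)[Si](C)(C)O[C@@H](c1cc(OC)c(OC)c(OC)c1)[C@@H](CC(=C)c1cc(OC)c(OC)c(OC)c1)C(=O)N1C(=O)OC[C@H]1Cc1ccccc1 | intermediate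
14 | (2S)-2-[(R)-(tert-butyldimethylsilyloxy)(3,4,5-trimethoxyphenyl)methyl]-4-(3,4,5-trimethoxyphenyl)pent-4-en-1-ol | CC(C)(C)[Si](C)(C)O[C@@H](c1cc(OC)c(OC)c(OC)c1)[C@@H](CC(=C)c1cc(OC)c(OC)c(OC)c1)CO | intermediate
15 | (2S)-2-[(R)-(tert-butyldimethylsilyloxy)(3,4,5-trimethoxyphenyl)methyl]-4-(3,4,5-trimethoxyphenyl)pentane-1,4,5-triol, both epimers at the new carbinol carbon (formed in the flask) | CC(C)(C)[Si](C)(C)O[C@@H](c1cc(OC)c(OC)c(OC)c1)[C@@H](CC(O)(CO)c1cc(OC)c(OC)c(OC)c1)CO | intermediate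
16 | (3S)-3-[(R)-(tert-butyldimethylsilyloxy)(3,4,5-trimethoxyphenyl)methyl]-4-hydroxy-1-(3,4,5-trimethoxyphenyl)butan-1-one (in equilibrium with 17) | CC(C)(C)[Si](C)(C)O[C@@H](c1cc(OC)c(OC)c(OC)c1)[C@@H](CC(=O)c1cc(OC)c(OC)c(OC)c1)CO | intermediate
17 | (4S)-4-[(R)-(tert-butyldimethylsilyloxy)(3,4,5-trimethoxyphenyl)methyl]-2-(3,4,5-trimethoxyphenyl)oxolan-2-ol, both epimers at the hemiketal carbon (formed in the flask) | CC(C)(C)[Si](C)(C)O[C@@H](c1cc(OC)c(OC)c(OC)c1)[C@@H]1COC(O)(c2cc(OC)c(OC)c(OC)c2)C1 | intermediate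
18 | tert-butyldimethylsilyl ether of (R)-[(3S)-5-(3,4,5-trimethoxyphenyl)-2,3-dihydrofuran-3-yl](3,4,5-trimethoxyphenyl)methanol | CC(C)(C)[Si](C)(C)O[C@@H](c1cc(OC)c(OC)c(OC)c1)[C@@H]1COC(c2cc(OC)c(OC)c(OC)c2)=C1 | intermediate
19 | (R)-[(3S)-5-(3,4,5-trimethoxyphenyl)-2,3-dihydrofuran-3-yl](3,4,5-trimethoxyphenyl)methanol | O[C@@H](c1cc(OC)c(OC)c(OC)c1)[C@@H]1COC(c2cc(OC)c(OC)c(OC)c2)=C1 | intermediate
20 | (bromomethyl)dimethylsilyl ether of 19 (key-step precursor) | BrC[Si](C)(C)O[C@@H](c1cc(OC)c(OC)c(OC)c1)[C@@H]1COC(c2cc(OC)c(OC)c(OC)c2)=C1 | intermediate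
21 | cis-fused oxasilinane–oxolane (2S,3R,4S,7R), ring C3–C6H2–SiMe2–O–C7H(Ar)–C4 fused to the oxolane at C3–C4, C2 aryl cis to C6 and C7 (key-step product) | C[Si]1(C)O[C@@H](c2cc(OC)c(OC)c(OC)c2)[C@@H]2CO[C@H](c3cc(OC)c(OC)c(OC)c3)[C@@H]2C1 | intermediate
22 | (R)-[(3S,4S,5S)-4-(hydroxymethyl)-5-(3,4,5-trimethoxyphenyl)oxolan-3-yl](3,4,5-trimethoxyphenyl)methanol | O[C@@H](c1cc(OC)c(OC)c(OC)c1)[C@@H]1CO[C@H](c2cc(OC)c(OC)c(OC)c2)[C@@H]1CO | intermediate
23 | (R)-[(3S,4S,5S)-4-[(tert-butyldimethylsilyloxy)methyl]-5-(3,4,5-trimethoxyphenyl)oxolan-3-yl](3,4,5-trimethoxyphenyl)methanol | O[C@@H](c1cc(OC)c(OC)c(OC)c1)[C@@H]1CO[C@H](c2cc(OC)c(OC)c(OC)c2)[C@@H]1CO[Si](C)(C)C(C)(C)C | intermediate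
24 | [(3S,4S,5S)-4-[(tert-butyldimethylsilyloxy)methyl]-5-(3,4,5-trimethoxyphenyl)oxolan-3-yl](3,4,5-trimethoxyphenyl)methanone | O=C(c1cc(OC)c(OC)c(OC)c1)[C@@H]1CO[C@H](c2cc(OC)c(OC)c(OC)c2)[C@@H]1CO[Si](C)(C)C(C)(C)C | intermediate
25 | [(3R,4S,5S)-4-[(tert-butyldimethylsilyloxy)methyl]-5-(3,4,5-trimethoxyphenyl)oxolan-3-yl](3,4,5-trimethoxyphenyl)methanone | O=C(c1cc(OC)c(OC)c(OC)c1)[C@H]1CO[C@H](c2cc(OC)c(OC)c(OC)c2)[C@@H]1CO[Si](C)(C)C(C)(C)C | intermediate
26 | [(3R,4S,5S)-4-(hydroxymethyl)-5-(3,4,5-trimethoxyphenyl)oxolan-3-yl](3,4,5-trimethoxyphenyl)methanone | COc1cc(C(=O)[C@H]2CO[C@H](c3cc(OC)c(OC)c(OC)c3)[C@@H]2CO)cc(OC)c1OC | target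

**Step count and risks**
Total: 16 steps. Longest linear sequence: 16 steps (1 → 26); 2, 6 and 9 enter as purchased materials.

Steps most likely to fail:

First, step 11. The silylmethyl radical may be reduced before it cyclises or may take the allylic C4–H by 1,5-hydrogen transfer. The chain may also be short because the stabilised C2 radical abstracts hydrogen slowly, and hydrogen delivery at C2 may show poor facial selectivity. The fallback sets out from 18 and comes back at 22: C6 is introduced as an acyl group, and C2 and C3 are set by hydrogenation. Trichloroacetyl chloride and pyridine (CH2Cl2, 0 °C → rt) should C-acylate the enol ether at C3 and give the 3-trichloroacetyl-4,5-dihydrofuran F1. Haloform-type methanolysis of F1 (K2CO3, MeOH, rt) should give the methyl 2-aryl-4,5-dihydrofuran-3-carboxylate F2. Hydrogenation of F2 (H2, 4 atm, Pd/C, EtOAc) should add both hydrogens to C2 and C3 from the face away from the bulky C4 substituent and give the all-cis oxolane ester F3. LiAlH4 (THF, −20 °C) should reduce F3 to the C6 primary alcohol F4, which still carries the C7 silyl ether, and Bu4NF (THF, rt) then frees diol 22 from F4.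

Second, step 8. The dehydration may stall at the hemiketal equilibrium, the electron-rich enol ether may hydrolyse or oligomerise under acid, or the benzylic silyl ether may ionise. The fallback sets out from 16 and comes back at 18: the hemiketal is fixed with MeOH and PPTS (cat.) at rt as the 2-methoxy-2-aryloxolane F5. TMSOTf with iPr2NEt (CH2Cl2, −20 °C → 0 °C) then removes methanol from F5 irreversibly under amine-buffered conditions and gives 18.

Third, step 6. Hydride may attack the ring carbonyl of the hindered imide and open the auxiliary, or the silyl group may migrate to the new primary alkoxide. The fallback sets out from 13 and comes back at 14: the auxiliary is displaced by LiSEt (EtSH, n-BuLi, THF, 0 °C) to give the S-ethyl thioester F6, and LiBH4 (THF, 0 °C) reduces F6 to 14.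

**Further compounds**
F1 | step 11 | 2,2,2-trichloro-1-[(4S)-4-[(R)-(tert-butyldimethylsilyloxy)(3,4,5-trimethoxyphenyl)methyl]-2-(3,4,5-trimethoxyphenyl)-4,5-dihydrofuran-3-yl]ethanone | CC(C)(C)[Si](C)(C)O[C@@H](c1cc(OC)c(OC)c(OC)c1)[C@@H]1COC(c2cc(OC)c(OC)c(OC)c2)=C1C(=O)C(Cl)(Cl)Cl
F2 | step 11 | methyl (4S)-4-[(R)-(tert-butyldimethylsilyloxy)(3,4,5-trimethoxyphenyl)methyl]-2-(3,4,5-trimethoxyphenyl)-4,5-dihydrofuran-3-carboxylate | CC(C)(C)[Si](C)(C)O[C@@H](c1cc(OC)c(OC)c(OC)c1)[C@@H]1COC(c2cc(OC)c(OC)c(OC)c2)=C1C(=O)OC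
F3 | step 11 | methyl (2S,3R,4S)-4-[(R)-(tert-butyldimethylsilyloxy)(3,4,5-trimethoxyphenyl)methyl]-2-(3,4,5-trimethoxyphenyl)oxolane-3-carboxylate (all-cis) | CC(C)(C)[Si](C)(C)O[C@@H](c1cc(OC)c(OC)c(OC)c1)[C@@H]1CO[C@H](c2cc(OC)c(OC)c(OC)c2)[C@@H]1C(=O)OC
F4 | step 11 | [(2S,3S,4S)-4-[(R)-(tert-butyldimethylsilyloxy)(3,4,5-trimethoxyphenyl)methyl]-2-(3,4,5-trimethoxyphenyl)oxolan-3-yl]methanol (all-cis) | CC(C)(C)[Si](C)(C)O[C@@H](c1cc(OC)c(OC)c(OC)c1)[C@@H]1CO[C@H](c2cc(OC)c(OC)c(OC)c2)[C@@H]1CO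
F5 | step 8 | (4S)-4-[(R)-(tert-butyldimethylsilyloxy)(3,4,5-trimethoxyphenyl)methyl]-2-methoxy-2-(3,4,5-trimethoxyphenyl)oxolane, both epimers at the ketal carbon | CC(C)(C)[Si](C)(C)O[C@@H](c1cc(OC)c(OC)c(OC)c1)[C@@H]1COC(OC)(c2cc(OC)c(OC)c(OC)c2)C1
F6 | step 6 | S-ethyl (2R)-2-[(R)-(tert-butyldimethylsilyloxy)(3,4,5-trimethoxyphenyl)methyl]-4-(3,4,5-trimethoxyphenyl)pent-4-enethioate | CCSC(=O)[C@H](CC(=C)c1cc(OC)c(OC)c(OC)c1)[C@@H](O[Si](C)(C)C(C)(C)C)c1cc(OC)c(OC)c(OC)c1
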